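**Plan**
Cuts: the two phenols are masked as benzyl ethers and C2=C3 is taken back to the saturated isoflavanone. Ring C is then opened at three bonds at once: C4a–C4, C4–C3 and O1–C2.
Enabling feature: the C4 carbonyl carbon of ring C is bonded only to C4a of ring A and to C3, the carbon that bears ring B, so it can be lifted out as CO. What remains is an ortho-iodophenol (ring A with O1) and a 1-arylvinyl boronate (C2=C3 with rings B and D).
Fragments: the iodophenol comes from resorcinol in two steps. The boronate comes from 2,4,6-trihydroxyacetophenone, whose acetyl group already holds C3, C2 and the crowded C1'–C3 bond.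
Ring order forward: rings A and B are bought. Ring D closes by acid-induced addition of the 4-OH to a C-prenyl group once the neighbouring 2-OH is methylated. Ring C closes last, in the carbonylative coupling and oxa-Michael step.
Stereochemistry: the target has no stereocentre. C3 of the isoflavanone is formed racemic and becomes sp2 again on dehydrogenation.

Key step: step 10

Remark: A and C are the benzo and pyranone rings of the chromone, B is the pendant aryl ring and D is the dimethylpyran ring fused to B. Plain numbers refer to the chromone, and names of the B/D unit use chroman numbering.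

**Step 1**
Reactants: 1 resorcinol
Product: 2 4-iodobenzene-1,3-diol (4-iodoresorcinol)
Conditions: ICl (1.0 equiv), Et2O, 0 °C to rt
Reagents that add atoms: iodine monochloride, ClI
Why: Electrophilic aromatic iodination; in ether ICl attacks C4 (para to one hydroxyl, ortho to the other) and not the crowded C2 between the two oxygens, which is the established outcome for resorcinol.

**Step 2**
Reactants: 2 4-iodobenzene-1,3-diol
Product: 3 5-(benzyloxy)-2-iodophenol
Conditions: BnBr (1.0 equiv), K2CO3 (1.1 equiv), acetone, rt to 50 °C
Reagents that add atoms: benzyl bromide, BrCc1ccccc1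
Why: Williamson etherification with one equivalent of bromide; the hydroxyl para to iodine is open and gives the more nucleophilic phenoxide, the hydroxyl next to iodine is shielded and less basic, and the isomeric and double ethers should be removable by chromatography.

**Step 3**
Reactants: 4 2,4,6-trihydroxyacetophenone; 5 prenyl bromide (1-bromo-3-methylbut-2-ene)
Product: 6 1-[2,4,6-trihydroxy-3-(3-methylbut-2-en-1-yl)phenyl]ethan-1-one
Conditions: KOH (1.0 equiv), H2O, 0 °C to rt, 5 (0.9 equiv) added slowly
Reagents that add atoms: none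
Why: Nuclear C-prenylation of the ambident acylphloroglucinol anion in water, a standard reaction of this class; C3 and C5 are equivalent, so one mono-C-prenyl product is possible, and a deficit of bromide limits double alkylation.

**Step 4**
Reactants: 6 1-[2,4,6-trihydroxy-3-(3-methylbut-2-en-1-yl)phenyl]ethan-1-one
Product: 7 1-[2-hydroxy-4,6-bis(methoxymethoxy)-3-(3-methylbut-2-en-1-yl)phenyl]ethan-1-one
Conditions: MOMCl (2.1 equiv), i-Pr2NEt (2.5 equiv), CH2Cl2, 0 °C to rt
Reagents that add atoms: chloromethyl methyl ether, COCCl
Why: MOM ether formation steered by chelation and size; the unchelated 4-OH reacts first, then the 6-OH with its free ortho position, while the 2-OH wedged between acetyl and prenyl stays hydrogen-bonded to the carbonyl, as is known for 3-alkylphloroacetophenones.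

**Step 5**
Reactants: 7 1-[2-hydroxy-4,6-bis(methoxymethoxy)-3-(3-methylbut-2-en-1-yl)phenyl]ethan-1-one
Product: 8 1-[2-methoxy-4,6-bis(methoxymethoxy)-3-(3-methylbut-2-en-1-yl)phenyl]ethan-1-one
Conditions: MeI (3 equiv), K2CO3 (2 equiv), DMF, 40 °C
Reagents that add atoms: iodomethane, CI
Why: Williamson methylation of the one remaining, chelated phenol with excess MeI in a dipolar aprotic solvent; MOM ethers, alkene and ketone are inert to K2CO3.

**Step 6**
Reactants: 8 1-[2-methoxy-4,6-bis(methoxymethoxy)-3-(3-methylbut-2-en-1-yl)phenyl]ethan-1-one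
Product: 10 1-(7-hydroxy-5-methoxy-2,2-dimethylchroman-6-yl)ethan-1-one, via free prenylated diphenol 9 (not isolated)
Conditions: 3 M HCl, MeOH, 55 °C; evaporate; then p-TsOH·H2O (20 mol%), toluene, 80 °C
Reagents that add atoms: none
Why: Acid acetal cleavage followed by Markovnikov intramolecular hydroalkoxylation of the prenyl alkene through its tertiary cation; only the 4-OH flanks the prenyl group, because the other neighbour is now a methyl ether, so a single 2,2-dimethylchroman (ring D) can form.

**Step 7**
Reactants: 10 1-(7-hydroxy-5-methoxy-2,2-dimethylchroman-6-yl)ethan-1-one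
Product: 11 1-[7-(benzyloxy)-5-methoxy-2,2-dimethylchroman-6-yl]ethan-1-one
Conditions: BnBr (1.3 equiv), K2CO3 (2 equiv), DMF, 60 °C
Reagents that add atoms: benzyl bromide, BrCc1ccccc1
Why: Williamson benzylation of the only phenol left, whose hydrogen bond to the acetyl group is overcome in warm DMF.

**Step 8**
Reactants: 11 1-[7-(benzyloxy)-5-methoxy-2,2-dimethylchroman-6-yl]ethan-1-one
Product: 12 1-[7-(benzyloxy)-5-methoxy-2,2-dimethylchroman-6-yl]vinyl trifluoromethanesulfonate
Conditions: KN(SiMe3)2 (1.2 equiv), THF, −78 °C; PhNTf2 (1.2 equiv), −78 to 0 °C; filtration through Et3N-washed silica, used at once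
Reagents that add atoms: N-phenylbis(trifluoromethanesulfonimide), O=S(=O)(N(c1ccccc1)S(=O)(=O)C(F)(F)F)C(F)(F)F
Why: Enolate O-sulfonylation; the methyl group is the only enolisable site, so one enol triflate forms, and cold, base-buffered handling answers the tendency of the electron-rich aryl group to assist ionisation.

**Step 9**
Reactants: 12 1-[7-(benzyloxy)-5-methoxy-2,2-dimethylchroman-6-yl]vinyl trifluoromethanesulfonate; 13 bis(pinacolato)diboron
Product: 14 2-{1-[7-(benzyloxy)-5-methoxy-2,2-dimethylchroman-6-yl]vinyl}-4,4,5,5-tetramethyl-1,3,2-dioxaborolane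
Conditions: PdCl2(PPh3)2 (3 mol%), PPh3 (6 mol%), KOPh (1.5 equiv), toluene, 50 °C
Reagents that add atoms: none
Why: Miyaura borylation of an alkenyl triflate under the mild phenoxide conditions developed for 1-substituted vinyl triflates; the non-polar solvent and low temperature disfavour heterolysis and elimination, and the ethers are spectators.

**Step 10**
Reactants: 3 5-(benzyloxy)-2-iodophenol (1.3 equiv); 14 2-{1-[7-(benzyloxy)-5-methoxy-2,2-dimethylchroman-6-yl]vinyl}-4,4,5,5-tetramethyl-1,3,2-dioxaborolane; 15 carbon monoxide
Product: 17 racemic 7-(benzyloxy)-3-[7-(benzyloxy)-5-methoxy-2,2-dimethylchroman-6-yl]chroman-4-one, via hydroxyaryl vinyl ketone 16 (not isolated)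
Conditions: CO (1 atm), PdCl2(dppf) (5 mol%), K2CO3 (3 equiv), anisole–H2O (20:1), 80 °C
Reagents that add atoms: none
Why: PdCl2(dppf) is reduced in the flask to zerovalent palladium, which adds oxidatively to the C–I bond of 3; migratory insertion of CO gives an aroylpalladium iodide (C4a–C4), and base-assisted transmetalation with 14 followed by reductive elimination forms C4–C3 and releases enone 16. The closest known reactions are the carbonylative Suzuki–Miyaura coupling of aryl iodides with alkenylboron reagents to aryl vinyl ketones and the base-induced closure of 2'-hydroxy-alpha-methylenedeoxybenzoins to isoflavanones. Ring C closes by 6-endo-trig oxa-Michael addition of the ortho phenoxide to the unsubstituted CH2 terminus (O1–C2), the only acceptor carbon, and this carbon stays accessible although ring B crowds C3. The C3 stereocentre arises from protonation of the resulting enolate with no controlling element, so 17 is racemic, which is harmless because C3 becomes sp2 in step 12. The step needs CO insertion to outrun transmetalation, and this is secured by the CO atmosphere, the ready migration of the electron-rich aryl group and the slow transmetalation of the di-ortho-substituted vinyl boronate. Capture of the aroylpalladium by phenoxide or water is the competing path and is countered by an excess of the cheap partner 3, a minimum of water and the chelating dppf ligand.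

**Step 11**
Reactants: 17 racemic 7-(benzyloxy)-3-[7-(benzyloxy)-5-methoxy-2,2-dimethylchroman-6-yl]chroman-4-one
Product: 18 {7-(benzyloxy)-3-[7-(benzyloxy)-5-methoxy-2,2-dimethylchroman-6-yl]-2H-chromen-4-yl}oxy(trimethyl)silane
Conditions: TMSOTf (1.5 equiv), Et3N (3 equiv), CH2Cl2, 0 °C to rt; cold aq NaHCO3 wash, used crude
Reagents that add atoms: trimethylsilyl trifluoromethanesulfonate, C[Si](C)(C)OS(=O)(=O)C(F)(F)F
Why: Soft enolisation with O-silylation (silyl enol ether formation); C3–H is the only alpha hydrogen and is axial to the carbonyl when ring B sits equatorial, so a single 4-silyloxy-2H-chromene forms and the stereocentre is erased.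

**Step 12**
Reactants: 18 {7-(benzyloxy)-3-[7-(benzyloxy)-5-methoxy-2,2-dimethylchroman-6-yl]-2H-chromen-4-yl}oxy(trimethyl)silane
Product: 19 7-(benzyloxy)-3-[7-(benzyloxy)-5-methoxy-2,2-dimethylchroman-6-yl]-4H-chromen-4-one
Conditions: DDQ (1.05 equiv), 2,4,6-collidine (1.5 equiv), CH2Cl2, 0 °C
Reagents that add atoms: none
Why: DDQ oxidation of a silyl enol ether; hydride loss from C2 gives an aromatic 4-silyloxybenzopyrylium ion that sheds silicon to leave the chromone, a process that is fast at 0 °C, whereas DDQ dehydrogenation of the electron-rich ring D and attack on aryl benzyl ethers need heat.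

**Step 13**
Reactants: 19 7-(benzyloxy)-3-[7-(benzyloxy)-5-methoxy-2,2-dimethylchroman-6-yl]-4H-chromen-4-one
Product: 20 glycyrrhizaisoflavone C, 7-hydroxy-3-(7-hydroxy-5-methoxy-2,2-dimethylchroman-6-yl)-4H-chromen-4-one
Conditions: H2 (1 atm), Pd/C (10 wt% Pd), EtOAc–MeOH, rt, stopped after uptake of two equivalents
Reagents that add atoms: none
Why: Catalytic hydrogenolysis of aryl benzyl ethers, the usual end game for isoflavones; the trisubstituted vinylogous-ester C2=C3 bond, screened by the di-ortho-substituted ring B, is reduced much more slowly.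

**Compound list**
1 | resorcinol | Oc1cccc(O)c1 | starting material
2 | 4-iodobenzene-1,3-diol | Oc1ccc(I)c(O)c1 | intermediate
3 | 5-(benzyloxy)-2-iodophenol | Oc1cc(OCc2ccccc2)ccc1I | intermediate
4 | 2,4,6-trihydroxyacetophenone | CC(=O)c1c(O)cc(O)cc1O | starting material
5 | prenyl bromide | CC(C)=CCBr | starting material
6 | 1-[2,4,6-trihydroxy-3-(3-methylbut-2-en-1-yl)phenyl]ethan-1-one | CC(=O)c1c(O)cc(O)c(CC=C(C)C)c1O | intermediate
7 | 1-[2-hydroxy-4,6-bis(methoxymethoxy)-3-(3-methylbut-2-en-1-yl)phenyl]ethan-1-one | CC(=O)c1c(OCOC)cc(OCOC)c(CC=C(C)C)c1O | intermediate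
8 | 1-[2-methoxy-4,6-bis(methoxymethoxy)-3-(3-methylbut-2-en-1-yl)phenyl]ethan-1-one | CC(=O)c1c(OCOC)cc(OCOC)c(CC=C(C)C)c1OC | intermediate
9 | 1-[4,6-dihydroxy-2-methoxy-3-(3-methylbut-2-en-1-yl)phenyl]ethan-1-one (formed in the flask) | CC(=O)c1c(O)cc(O)c(CC=C(C)C)c1OC | intermediate
10 | 1-(7-hydroxy-5-methoxy-2,2-dimethylchroman-6-yl)ethan-1-one | COc1c2c(cc(O)c1C(C)=O)OC(C)(C)CC2 | intermediate
11 | 1-[7-(benzyloxy)-5-methoxy-2,2-dimethylchroman-6-yl]ethan-1-one | COc1c2c(cc(OCc3ccccc3)c1C(C)=O)OC(C)(C)CC2 | intermediate
12 | 1-[7-(benzyloxy)-5-methoxy-2,2-dimethylchroman-6-yl]vinyl trifluoromethanesulfonate | C=C(OS(=O)(=O)C(F)(F)F)c1c(OC)c2c(cc1OCc1ccccc1)OC(C)(C)CC2 | intermediate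
13 | bis(pinacolato)diboron | CC1(C)OB(B2OC(C)(C)C(C)(C)O2)OC1(C)C | starting material
14 | 2-{1-[7-(benzyloxy)-5-methoxy-2,2-dimethylchroman-6-yl]vinyl}-4,4,5,5-tetramethyl-1,3,2-dioxaborolane | C=C(B1OC(C)(C)C(C)(C)O1)c1c(OC)c2c(cc1OCc1ccccc1)OC(C)(C)CC2 | intermediate
15 | carbon monoxide | [C-]#[O+] | starting material
16 | 1-[4-(benzyloxy)-2-hydroxyphenyl]-2-[7-(benzyloxy)-5-methoxy-2,2-dimethylchroman-6-yl]prop-2-en-1-one (formed in the flask) | C=C(C(=O)c1ccc(OCc2ccccc2)cc1O)c1c(OC)c2c(cc1OCc1ccccc1)OC(C)(C)CC2 | intermediate
17 | 7-(benzyloxy)-3-[7-(benzyloxy)-5-methoxy-2,2-dimethylchroman-6-yl]chroman-4-one, racemic at C3 (one enantiomer drawn) | COc1c2c(cc(OCc3ccccc3)c1[C@@H]1COc3cc(OCc4ccccc4)ccc3C1=O)OC(C)(C)CC2 | intermediate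
18 | {7-(benzyloxy)-3-[7-(benzyloxy)-5-methoxy-2,2-dimethylchroman-6-yl]-2H-chromen-4-yl}oxy(trimethyl)silane | COc1c2c(cc(OCc3ccccc3)c1C1=C(O[Si](C)(C)C)c3ccc(OCc4ccccc4)cc3OC1)OC(C)(C)CC2 | intermediate
19 | 7-(benzyloxy)-3-[7-(benzyloxy)-5-methoxy-2,2-dimethylchroman-6-yl]-4H-chromen-4-one | COc1c2c(cc(OCc3ccccc3)c1-c1coc3cc(OCc4ccccc4)ccc3c1=O)OC(C)(C)CC2 | intermediate
20 | glycyrrhizaisoflavone C (achiral) | COc1c2c(cc(O)c1-c1coc3cc(O)ccc3c1=O)OC(C)(C)CC2 | target

**Step count and risks**
Total step count: 13. Longest linear sequence: 11 steps (steps 3 to 13, from 2,4,6-trihydroxyacetophenone). Steps 1 and 2 form the short branch that joins at step 10.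

**Step 10.** Transmetalation of the di-ortho-substituted vinyl boronate may be so slow that the aroylpalladium is intercepted by phenoxide or water (ester or acid formation), while the boronate is lost by protodeboronation.
- The fallback exchanges the roles of the two partners and sets out from 3 and 12.
- Miyaura borylation of 3 (13, PdCl2(dppf), KOAc, dioxane, 80 °C) would give 5-(benzyloxy)-2-(4,4,5,5-tetramethyl-1,3,2-dioxaborolan-2-yl)phenol F1.
- Enol triflate 12 then acts as the electrophile under CO (1 atm, PdCl2(dppf), K2CO3, KI, anisole, 80 °C).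
- The crowded fragment now enters by oxidative addition and CO insertion, which tolerate bulk, and the ordinary aryl boronate F1 does the transmetalation.
- The same enone 16 results and closes to 17, where the route is rejoined.

**Step 8.** The enol triflate may be lost by aryl-assisted heterolysis, hydrolysis back to the ketone, or elimination during isolation or in step 9.
- The fallback replaces the super leaving group by iodide and sets out from 11.
- Condensation with N2H4·H2O (Et3N, EtOH, reflux) would give 1-[7-(benzyloxy)-5-methoxy-2,2-dimethylchroman-6-yl]ethan-1-one hydrazone F2.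
- Barton vinyl iodide synthesis (I2, 1,1,3,3-tetramethylguanidine, THF, 0 °C) would give 7-(benzyloxy)-6-(1-iodovinyl)-5-methoxy-2,2-dimethylchroman F3.
- F3 is borylated with 13 under the conditions of step 9 and comes back to the route at 14.

**Step 12.** Hydride abstraction at the benzylic C4 of the trioxygenated ring D may compete with oxidation of the enol silane, so that the oxidant is shared between two sites.
- The fallback accepts oxidation at both sites and corrects it at the end. It sets out from 17.
- Excess DDQ in refluxing dioxane is the classical condition both for isoflavanone to isoflavone and for 2,2-dimethylchroman to chromene. It would give 7-(benzyloxy)-3-[7-(benzyloxy)-5-methoxy-2,2-dimethyl-2H-chromen-6-yl]-4H-chromen-4-one F4.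
- Hydrogenation over Pd/C (H2, 1 atm, EtOAc–MeOH) then saturates the reactive chromene double bond and cleaves both benzyl ethers in one operation, arriving at 20.

**Further compounds**
F1 | step 10 | 5-(benzyloxy)-2-(4,4,5,5-tetramethyl-1,3,2-dioxaborolan-2-yl)phenol | Oc1cc(OCc2ccccc2)ccc1B1OC(C)(C)C(C)(C)O1
F2 | step 8 | 1-[7-(benzyloxy)-5-methoxy-2,2-dimethylchroman-6-yl]ethan-1-one hydrazone (C=N geometry not defined) | COc1c2c(cc(OCc3ccccc3)c1C(C)=NN)OC(C)(C)CC2
F3 | step 8 | 7-(benzyloxy)-6-(1-iodovinyl)-5-methoxy-2,2-dimethylchroman | C=C(I)c1c(OC)c2c(cc1OCc1ccccc1)OC(C)(C)CC2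
F4 | step 12 | 7-(benzyloxy)-3-[7-(benzyloxy)-5-methoxy-2,2-dimethyl-2H-chromen-6-yl]-4H-chromen-4-one | COc1c2c(cc(OCc3ccccc3)c1-c1coc3cc(OCc4ccccc4)ccc3c1=O)OC(C)(C)C=C2
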